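Starting material does not vanish, so the readings ought to add up to the charge; yet at the last reading they come to 38.0% in larch, 35.0% in oak and 40.0% in birch, and the rest sits somewhere you cannot read.

in all of them: free catalyst 10 mM; second catalyst 30 mM
- larch: starting material 0.41 M; reagent 0.287 M; run made earlier
- oak: starting material 0.41 M; reagent 0.40 M; run made earlier
- birch: starting material 0.41 M; reagent 0.63 M; run made earlier
- autumn: starting material 0.41 M (fed, over 3.00 h); reagent 0.287 M; all but starting material at the start; starting material goes in evenly over 3.00 h, the run ends at 3.0 h; time 3.0 h
- spring: starting material 0.41 M; reagent 0.287 M; one stirred flow tank at steady state, fed with the mixture as stated, mean residence time 3.0 h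
- midnight: starting material 0.41 M; reagent 0.287 M; everything together in a closed stirred flask, run for 3.0 h; time 3.0 h
- dawn: starting material 0.41 M; reagent 0.287 M (fed, over 3.00 h); all but reagent at the start; reagent goes in evenly over 3.00 h, the run ends at 3.0 h; time 3.0 h

- larch (time / min: open intermediate / %, target / %, starting material / %): 10.0: 15, 0, 37; 25.0: 27, 5, 16; 50.0: 20, 9, 5; 80.0: 19, 15, 4; 120: 14, 24, 0
- oak (time / min: open intermediate / %, target / %, starting material / %): 20.0: 22, 8, 18; 40.0: 19, 10, 9; 60.0: 21, 16, 4; 80.0: 14, 20, 0; 120: 9, 26, 0
- birch (time / min: open intermediate / %, target / %, starting material / %): 8.00: 13, 1, 41; 15.0: 18, 1, 23; 30.0: 19, 6, 11; 60.0: 16, 19, 5; 120: 9, 31, 0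

(readings scatter by 2 percentage points)

- the stated concentrations are those of everything mixed, before any reaction; amounts are the same in each set-up
- the feed brings no volume worth counting
- the earlier runs were made in a closed, stirred flask

- the set-up with the highest amount of open intermediate at the outlet or at the end, in percent of the starting material put in ("none" if the first two lie within 2 percentage points) (autumn / spring / midnight / dawn / none)
- amount of open intermediate at the outlet or at the end, in percent of the starting material put in, autumn
- amount of open intermediate at the outlet or at the end, in percent of the starting material put in, spring
- amount of open intermediate at the outlet or at the end, in percent of the starting material put in, midnight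
- amount of open intermediate at the outlet or at the end, in percent of the starting material put in, dawn

The fall of starting material looks alike at both reagent charges: larch holds 16% after 25.0 min, birch 11% after 30.0 min. In larch, the fractional loss reads 0.0994 /min while on average 0.634 of the charge remains, but 0.0559 /min at 0.250. So you read two routes: a pseudo-first-order one, and an unseen one that goes with the square of the fraction left, with slope 0.114 /min.

Take equal shares as the zero of the scale. The two routes tie at the crossover fraction, the fraction of the charge left at which each takes an equal share, read here as 0.241. With this catalyst charge, at a given fraction left, the share going to open intermediate is crossover over crossover plus fraction.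

A closed flask run down from the whole charge averages a share of 0.395, so I reckon that for midnight and dawn. Feeding evenly, autumn should hold near 0.131, with share 0.648, so I put autumn above them.

The forecast named autumn, with 29% there, 24% in spring, 8.5% in midnight and 13% in dawn: “slow feed keeps starting material near 12%, selectivity about 64%”. The flask gives autumn as best, with 28.4% there, 23.6% in spring, 9.00% in midnight and 16.3% in dawn.

    starting material + free catalyst → free catalyst + open intermediate (k = 2.86 /M/min)
    second catalyst + open intermediate ⇌ catalyst intermediate (K = 0.490 /M, k = 1.80 /M/min)
    reagent + catalyst intermediate → second catalyst + target (k = 3.88 /M/min)
    2 starting material → homo dimer (k = 0.145 /M/min)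
    starting material + target → side product (k = 0.0509 /M/min)

Autumn's starting material peaks at 0.124 of the charge, below crossover. The homo dimer is part of the reason: without that step midnight rises from 9.00% to 38.4%, autumn from 28.4% to 41.4%. The spring tank stands at 0.108 of the charge, so by the same rule its share is 0.692, and its outlet holds 23.6% open intermediate.

All runs were generated by integration on assumed constants; noise was put on by code.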